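**Plan**

- Cuts, in retrosynthetic order: the four O–benzyl bonds; the C(=O)–ring C bond (aryl addition to an α-aryl aldehyde, then oxidation); the ring B C5–CH bond, traced through an aromatic Claisen rearrangement back to a phenol O–allyl bond; the lactone C3–CH2(ring A) bond; the lactone O1–C2 and O1–C5 bonds together; the two ring bonds of a ketene [2+2] adduct on the allyl group of eugenol.
- Forward: the eugenol allyl group becomes a 3-benzylcyclobutanone, which is ring-expanded to the γ-lactone; ring A is attached at C3, the three-carbon chain is grown on ring B, and ring C is joined last.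
- Enabling feature: without its C3 arm the lactone has a single stereocentre, C4, whose ring neighbours C3 and C5 are both CH2. Removing O1 leaves a cyclobutanone with C4 on a mirror plane, so oxygen insertion into one of two enantiotopic C(=O)–CH2 bonds makes the ring and the stereocentre at once.
- Stereochemistry: C4 (R) from the chiral Sc(OTf)3–N,N'-dioxide catalyst; C3 (R) by alkylation trans to the C4 arm; the side-chain centre (S) from (S)-but-3-en-2-ol through Mitsunobu inversion and suprafacial [3,3] transfer, then carried through non-basic steps only.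

Key step: step 4

Remark: both antipodes of the pipecolic acid-derived N,N'-dioxide ligand are accessible; the one that delivers the R lactone is to be fixed on a pilot run and used throughout.

Step 1
Reactants: 1 eugenol
Product: 2 (4-allyl-2-methoxyphenoxy)triisopropylsilane
Conditions: TIPSCl, imidazole, DMF, rt
Reagents that add atoms: triisopropylsilyl chloride, CC(C)[Si](Cl)(C(C)C)C(C)C
Why: Imidazole-promoted O-silylation (silyl ether protection) masks the phenol against the acid chloride, zinc salts, peracid and amide base of the following steps, and the aryl silyl ether can later be cleaved by fluoride without touching benzyl ethers.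

Step 2
Reactants: 2 (4-allyl-2-methoxyphenoxy)triisopropylsilane; 3 trichloroacetyl chloride
Product: 5 2,2-dichloro-3-[3-methoxy-4-(triisopropylsilyloxy)benzyl]cyclobutan-1-one (racemic), via dichloroketene 4 (not isolated)
Conditions: Zn, Et2O/DME, slow addition of 3, 35 °C
Reagents that add atoms: none
Why: Zinc dehalogenation of 3 releases dichloroketene, which undergoes a thermal ketene–alkene [2+2] cycloaddition with the terminal alkene, the carbonyl carbon bonding to the CH2 terminus so that the benzyl-bearing carbon becomes C3 of the cyclobutanone.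

Step 3
Reactants: 5 2,2-dichloro-3-[3-methoxy-4-(triisopropylsilyloxy)benzyl]cyclobutan-1-one
Product: 6 3-[3-methoxy-4-(triisopropylsilyloxy)benzyl]cyclobutan-1-one
Conditions: Zn, AcOH, rt to 50 °C
Reagents that add atoms: none
Why: Reductive dehalogenation of the α,α-dichloro ketone by zinc in acetic acid removes both chlorine atoms and leaves the achiral ketone in which C3 lies on a mirror plane.

Step 4
Reactants: 6 3-[3-methoxy-4-(triisopropylsilyloxy)benzyl]cyclobutan-1-one
Product: 8 (R)-4-[3-methoxy-4-(triisopropylsilyloxy)benzyl]dihydrofuran-2(3H)-one, via Criegee adduct 7 (not isolated)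
Conditions: m-CPBA (1.5 equiv), Sc(OTf)3 (5 mol%), chiral N,N'-dioxide ligand (pipecolic acid-derived, 2,6-diisopropylanilide arms, 5 mol%), EtOAc, −20 °C
Reagents that add atoms: 3-chloroperoxybenzoic acid (m-CPBA), OOC(=O)c1cccc(Cl)c1
Why: The Sc(OTf)3–N,N'-dioxide complex binds the ketone, the peracid adds to the carbonyl to give the tetrahedral Criegee adduct 7, and the ring CH2 antiperiplanar to the O–O bond migrates to oxygen as 3-chlorobenzoate leaves, so the C2–O1 and O1–C5 bonds of the lactone are both made here. The closest known reaction type is the catalytic asymmetric Baeyer–Villiger oxidation of prochiral 3-substituted cyclobutanones with chiral N,N'-dioxide–Sc(OTf)3 complexes and peracids. The five-membered lactone is not closed by a cyclisation but arises by one-atom ring expansion (1,2-shift) of the four-membered ketone, driven by release of ring strain. C4 becomes stereogenic without any bond to it being made or broken, its R configuration being decided only by which of the two enantiotopic CH2 groups the chiral ligand sphere allows to migrate. Only enantiotopic-group selectivity is needed, since both α-carbons are CH2 and give the same constitution, and the strained ketone reacts at −20 °C, where the electron-rich arene and the silyl ether are inert to the peracid.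

Step 5
Reactants: 9 [4-(benzyloxy)-3-methoxyphenyl]methanol
Product: 10 1-(benzyloxy)-4-(bromomethyl)-2-methoxybenzene
Conditions: PBr3, Et2O, 0 °C; used without storage
Reagents that add atoms: phosphorus tribromide, BrP(Br)Br
Why: Nucleophilic substitution of the benzylic alcohol through its phosphite ester gives the reactive ring A electrophile, which is taken on directly because electron-rich benzyl bromides do not keep well.

Step 6
Reactants: 8 (R)-4-[3-methoxy-4-(triisopropylsilyloxy)benzyl]dihydrofuran-2(3H)-one; 10 1-(benzyloxy)-4-(bromomethyl)-2-methoxybenzene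
Product: 12 (3R,4R)-3-[4-(benzyloxy)-3-methoxybenzyl]-4-[3-methoxy-4-(triisopropylsilyloxy)benzyl]dihydrofuran-2(3H)-one, via lithium enolate 11 (not isolated)
Conditions: LiN(iPr)2 (LDA), THF, −78 °C; then 10, DMPU, −78 to −40 °C
Reagents that add atoms: none
Why: Diastereoselective enolate alkylation, in which the lactone lithium enolate is attacked by the benzylic bromide on the face opposite the C4 arm, should set C3 as R and trans to C4, the arrangement common to the dibenzylbutyrolactone lignans.

Step 7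
Reactants: 12 (3R,4R)-3-[4-(benzyloxy)-3-methoxybenzyl]-4-[3-methoxy-4-(triisopropylsilyloxy)benzyl]dihydrofuran-2(3H)-one
Product: 13 (3R,4R)-3-[4-(benzyloxy)-3-methoxybenzyl]-4-(4-hydroxy-3-methoxybenzyl)dihydrofuran-2(3H)-one
Conditions: TBAF, AcOH, THF, 0 °C
Reagents that add atoms: none
Why: Fluoride-induced cleavage of the aryl silyl ether frees the ring B phenol alone, acetic acid buffering the medium so that the lactone and the benzyl ether are not touched.

Step 8
Reactants: 14 (S)-but-3-en-2-ol; 15 (Z)-1,4-bis(benzyloxy)but-2-ene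
Product: 16 (2S,3E)-5-(benzyloxy)pent-3-en-2-ol
Conditions: 15 in excess, second-generation Grubbs catalyst RuCl2(=CHPh)(PCy3)(1,3-dimesitylimidazolidin-2-ylidene) (3 mol%), CH2Cl2, 40 °C
Reagents that add atoms: none
Why: Olefin cross-metathesis between the slowly homodimerising secondary allylic alcohol and an excess of the reactive symmetrical alkene should give the E-disubstituted allylic alcohol, the carbinol stereocentre of 14 taking no part.

Step 9
Reactants: 13 (3R,4R)-3-[4-(benzyloxy)-3-methoxybenzyl]-4-(4-hydroxy-3-methoxybenzyl)dihydrofuran-2(3H)-one; 16 (2S,3E)-5-(benzyloxy)pent-3-en-2-ol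
Product: 17 (3R,4R)-3-[4-(benzyloxy)-3-methoxybenzyl]-4-(4-{[(2R,3E)-5-(benzyloxy)pent-3-en-2-yl]oxy}-3-methoxybenzyl)dihydrofuran-2(3H)-one
Conditions: PPh3, DIAD, toluene, 0 °C to rt
Reagents that add atoms: none
Why: In the Mitsunobu reaction the phenol displaces the phosphonium-activated secondary allylic alcohol by SN2 with inversion, turning the S carbinol into the R aryl ether.

Step 10
Reactants: 17 (3R,4R)-3-[4-(benzyloxy)-3-methoxybenzyl]-4-(4-{[(2R,3E)-5-(benzyloxy)pent-3-en-2-yl]oxy}-3-methoxybenzyl)dihydrofuran-2(3H)-one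
Product: 19 (3R,4R)-3-[4-(benzyloxy)-3-methoxybenzyl]-4-{3-[(2S,3E)-1-(benzyloxy)pent-3-en-2-yl]-4-hydroxy-5-methoxybenzyl}dihydrofuran-2(3H)-one, via ortho-dienone 18 (not isolated)
Conditions: N,N-diethylaniline, degassed, 180 °C, sealed vessel
Reagents that add atoms: none
Why: The aromatic Claisen rearrangement is a suprafacial [3,3] shift through a chair transition state with the methyl group pseudo-equatorial, so the R ether carbon is exchanged for the S benzylic carbon and an E alkene, the new bond going to C5 of ring B, the only ortho position that carries hydrogen and lets dienone 18 tautomerise to the phenol.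

Step 11
Reactants: 19 (3R,4R)-3-[4-(benzyloxy)-3-methoxybenzyl]-4-{3-[(2S,3E)-1-(benzyloxy)pent-3-en-2-yl]-4-hydroxy-5-methoxybenzyl}dihydrofuran-2(3H)-one
Product: 20 (3R,4R)-3-[4-(benzyloxy)-3-methoxybenzyl]-4-{4-(benzyloxy)-3-[(2S,3E)-1-(benzyloxy)pent-3-en-2-yl]-5-methoxybenzyl}dihydrofuran-2(3H)-one
Conditions: BnBr, K2CO3, DMF, 40 °C
Reagents that add atoms: benzyl bromide, BrCc1ccccc1
Why: Williamson etherification caps the hindered phenol before ozonolysis and oxidation and prevents hemiacetal formation with the coming aldehyde, K2CO3 being too weak to deprotonate the benzylic C–H and C3 of the lactone already being in its favoured trans arrangement.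

Step 12
Reactants: 20 (3R,4R)-3-[4-(benzyloxy)-3-methoxybenzyl]-4-{4-(benzyloxy)-3-[(2S,3E)-1-(benzyloxy)pent-3-en-2-yl]-5-methoxybenzyl}dihydrofuran-2(3H)-one
Product: 22 (3R,4R)-3-[4-(benzyloxy)-3-methoxybenzyl]-4-{4-(benzyloxy)-3-[(2S)-1-(benzyloxy)-3-oxopropan-2-yl]-5-methoxybenzyl}dihydrofuran-2(3H)-one, via ozonide 21 (not isolated)
Conditions: O3, CH2Cl2, −78 °C, Sudan Red 7B end point; then PPh3, −78 °C to rt; crude 22 used at once
Reagents that add atoms: ozone, [O-][O+]=O
Why: Ozonolysis with reductive work-up cleaves the only alkene, which reacts with ozone far faster than the alkoxyarenes, and PPh3 reduces ozonide 21 under neutral conditions that should leave the enolisable α-aryl aldehyde configurationally intact.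

Step 13
Reactants: 22 (3R,4R)-3-[4-(benzyloxy)-3-methoxybenzyl]-4-{4-(benzyloxy)-3-[(2S)-1-(benzyloxy)-3-oxopropan-2-yl]-5-methoxybenzyl}dihydrofuran-2(3H)-one; 23 1-(benzyloxy)-4-bromo-2-methoxybenzene
Product: 25 (3R,4R)-3-[4-(benzyloxy)-3-methoxybenzyl]-4-{4-(benzyloxy)-3-[(2S)-1-(benzyloxy)-3-[4-(benzyloxy)-3-methoxyphenyl]-3-hydroxypropan-2-yl]-5-methoxybenzyl}dihydrofuran-2(3H)-one (both carbinol epimers), via aryl Grignard reagent 24 (not isolated)
Conditions: 23, Mg, THF; then 22, LaCl3·2LiCl (0.3 equiv), THF, −78 °C; aq NH4Cl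
Reagents that add atoms: none
Why: Grignard addition of the aryl-magnesium reagent to the aldehyde is much faster than attack on the lactone at −78 °C, the oxophilic lanthanum salt favouring carbonyl addition over enolisation, and the uncontrolled carbinol centre is of no consequence because it is oxidised next.

Step 14
Reactants: 25 (3R,4R)-3-[4-(benzyloxy)-3-methoxybenzyl]-4-{4-(benzyloxy)-3-[(2S)-1-(benzyloxy)-3-[4-(benzyloxy)-3-methoxyphenyl]-3-hydroxypropan-2-yl]-5-methoxybenzyl}dihydrofuran-2(3H)-one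
Product: 26 (3R,4R)-3-[4-(benzyloxy)-3-methoxybenzyl]-4-{4-(benzyloxy)-3-[(2S)-1-(benzyloxy)-3-[4-(benzyloxy)-3-methoxyphenyl]-3-oxopropan-2-yl]-5-methoxybenzyl}dihydrofuran-2(3H)-one
Conditions: Dess–Martin periodinane, CH2Cl2, 0 °C to rt
Reagents that add atoms: none
Why: Dess–Martin oxidation converts both epimers of the secondary benzylic alcohol into the aryl ketone without base and at low temperature, which should preserve the now doubly activated α-stereocentre.

Step 15
Reactants: 26 (3R,4R)-3-[4-(benzyloxy)-3-methoxybenzyl]-4-{4-(benzyloxy)-3-[(2S)-1-(benzyloxy)-3-[4-(benzyloxy)-3-methoxyphenyl]-3-oxopropan-2-yl]-5-methoxybenzyl}dihydrofuran-2(3H)-one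
Product: 27 (3R,4R)-3-(4-hydroxy-3-methoxybenzyl)-4-{4-hydroxy-3-[(2S)-1-hydroxy-3-(4-hydroxy-3-methoxyphenyl)-3-oxopropan-2-yl]-5-methoxybenzyl}dihydrofuran-2(3H)-one (CNP0191394.1)
Conditions: H2 (1 atm), 10% Pd/C, EtOAc/EtOH, rt, stopped when debenzylation is complete
Reagents that add atoms: none
Why: Catalytic hydrogenolysis removes the three aryl benzyl ethers and the primary benzyl ether under neutral conditions, while the ketone, deactivated by its para-oxygenated ring and flanked by a tertiary carbon, should be reduced more slowly and the base-labile α-centre is not exposed to acid or base.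

**Compound list**

1 | eugenol (4-allyl-2-methoxyphenol) | COc1cc(CC=C)ccc1O | starting material
2 | (4-allyl-2-methoxyphenoxy)triisopropylsilane | COc1cc(CC=C)ccc1O[Si](C(C)C)(C(C)C)C(C)C | intermediate
3 | trichloroacetyl chloride | ClC(Cl)(Cl)C(Cl)=O | starting material
4 | dichloroketene | ClC(Cl)=C=O | intermediate
5 | 2,2-dichloro-3-[3-methoxy-4-(triisopropylsilyloxy)benzyl]cyclobutan-1-one (racemic) | COc1cc(CC2CC(=O)C2(Cl)Cl)ccc1O[Si](C(C)C)(C(C)C)C(C)C | intermediate
6 | 3-[3-methoxy-4-(triisopropylsilyloxy)benzyl]cyclobutan-1-one | COc1cc(CC2CC(=O)C2)ccc1O[Si](C(C)C)(C(C)C)C(C)C | intermediate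
7 | Criegee adduct, 1-hydroxy-3-[3-methoxy-4-(triisopropylsilyloxy)benzyl]cyclobutyl 3-chloroperoxybenzoate | COc1cc(CC2CC(O)(OOC(=O)c3cccc(Cl)c3)C2)ccc1O[Si](C(C)C)(C(C)C)C(C)C | intermediate
8 | (R)-4-[3-methoxy-4-(triisopropylsilyloxy)benzyl]dihydrofuran-2(3H)-one | O=C1C[C@@H](Cc2ccc(O[Si](C(C)C)(C(C)C)C(C)C)c(OC)c2)CO1 | intermediate
9 | [4-(benzyloxy)-3-methoxyphenyl]methanol | COc1cc(CO)ccc1OCc1ccccc1 | starting material
10 | 1-(benzyloxy)-4-(bromomethyl)-2-methoxybenzene | COc1cc(CBr)ccc1OCc1ccccc1 | intermediate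
11 | lithium (4R)-4-[3-methoxy-4-(triisopropylsilyloxy)benzyl]-4,5-dihydrofuran-2-olate (lithium enolate of 8) | [Li]OC1=C[C@@H](Cc2ccc(O[Si](C(C)C)(C(C)C)C(C)C)c(OC)c2)CO1 | intermediate
12 | (3R,4R)-3-[4-(benzyloxy)-3-methoxybenzyl]-4-[3-methoxy-4-(triisopropylsilyloxy)benzyl]dihydrofuran-2(3H)-one | COc1cc(C[C@H]2C(=O)OC[C@@H]2Cc2ccc(O[Si](C(C)C)(C(C)C)C(C)C)c(OC)c2)ccc1OCc1ccccc1 | intermediate
13 | (3R,4R)-3-[4-(benzyloxy)-3-methoxybenzyl]-4-(4-hydroxy-3-methoxybenzyl)dihydrofuran-2(3H)-one | COc1cc(C[C@H]2C(=O)OC[C@@H]2Cc2ccc(O)c(OC)c2)ccc1OCc1ccccc1 | intermediate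
14 | (S)-but-3-en-2-ol | C[C@H](O)C=C | starting material
15 | (Z)-1,4-bis(benzyloxy)but-2-ene | c1ccccc1COC/C=C\COCc1ccccc1 | starting material
16 | (2S,3E)-5-(benzyloxy)pent-3-en-2-ol | C[C@H](O)/C=C/COCc1ccccc1 | intermediate
17 | (3R,4R)-3-[4-(benzyloxy)-3-methoxybenzyl]-4-(4-{[(2R,3E)-5-(benzyloxy)pent-3-en-2-yl]oxy}-3-methoxybenzyl)dihydrofuran-2(3H)-one | COc1cc(C[C@H]2C(=O)OC[C@@H]2Cc2ccc(O[C@H](C)/C=C/COCc3ccccc3)c(OC)c2)ccc1OCc1ccccc1 | intermediate
18 | ortho-dienone, keto tautomer of 19 with ring B as a 6-substituted 2-methoxycyclohexa-2,4-dien-1-one (ring sp3 centre undefined) | COc1cc(C[C@H]2C(=O)OC[C@@H]2CC2=CC([C@@H](COCc3ccccc3)/C=C/C)C(=O)C(OC)=C2)ccc1OCc1ccccc1 | intermediate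
19 | (3R,4R)-3-[4-(benzyloxy)-3-methoxybenzyl]-4-{3-[(2S,3E)-1-(benzyloxy)pent-3-en-2-yl]-4-hydroxy-5-methoxybenzyl}dihydrofuran-2(3H)-one | COc1cc(C[C@H]2C(=O)OC[C@@H]2Cc2cc(OC)c(O)c([C@@H](COCc3ccccc3)/C=C/C)c2)ccc1OCc1ccccc1 | intermediate
20 | (3R,4R)-3-[4-(benzyloxy)-3-methoxybenzyl]-4-{4-(benzyloxy)-3-[(2S,3E)-1-(benzyloxy)pent-3-en-2-yl]-5-methoxybenzyl}dihydrofuran-2(3H)-one | COc1cc(C[C@H]2C(=O)OC[C@@H]2Cc2cc(OC)c(OCc3ccccc3)c([C@@H](COCc3ccccc3)/C=C/C)c2)ccc1OCc1ccccc1 | intermediate
21 | ozonide of 20, the propenyl group replaced by a 5-methyl-1,2,4-trioxolan-3-yl ring (ring centres undefined) | COc1cc(C[C@H]2C(=O)OC[C@@H]2Cc2cc(OC)c(OCc3ccccc3)c([C@@H](COCc3ccccc3)C3OOC(C)O3)c2)ccc1OCc1ccccc1 | intermediate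
22 | (3R,4R)-3-[4-(benzyloxy)-3-methoxybenzyl]-4-{4-(benzyloxy)-3-[(2S)-1-(benzyloxy)-3-oxopropan-2-yl]-5-methoxybenzyl}dihydrofuran-2(3H)-one | COc1cc(C[C@H]2C(=O)OC[C@@H]2Cc2cc(OC)c(OCc3ccccc3)c([C@@H](COCc3ccccc3)C=O)c2)ccc1OCc1ccccc1 | intermediate
23 | 1-(benzyloxy)-4-bromo-2-methoxybenzene | COc1cc(Br)ccc1OCc1ccccc1 | starting material
24 | [4-(benzyloxy)-3-methoxyphenyl]magnesium bromide | COc1cc([Mg]Br)ccc1OCc1ccccc1 | intermediate
25 | (3R,4R)-3-[4-(benzyloxy)-3-methoxybenzyl]-4-{4-(benzyloxy)-3-[(2S)-1-(benzyloxy)-3-[4-(benzyloxy)-3-methoxyphenyl]-3-hydroxypropan-2-yl]-5-methoxybenzyl}dihydrofuran-2(3H)-one (both carbinol epimers) | COc1cc(C[C@H]2C(=O)OC[C@@H]2Cc2cc(OC)c(OCc3ccccc3)c([C@@H](COCc3ccccc3)C(O)c3ccc(OCc4ccccc4)c(OC)c3)c2)ccc1OCc1ccccc1 | intermediate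
26 | (3R,4R)-3-[4-(benzyloxy)-3-methoxybenzyl]-4-{4-(benzyloxy)-3-[(2S)-1-(benzyloxy)-3-[4-(benzyloxy)-3-methoxyphenyl]-3-oxopropan-2-yl]-5-methoxybenzyl}dihydrofuran-2(3H)-one | COc1cc(C[C@H]2C(=O)OC[C@@H]2Cc2cc(OC)c(OCc3ccccc3)c([C@@H](COCc3ccccc3)C(=O)c3ccc(OCc4ccccc4)c(OC)c3)c2)ccc1OCc1ccccc1 | intermediate
27 | (3R,4R)-3-(4-hydroxy-3-methoxybenzyl)-4-{4-hydroxy-3-[(2S)-1-hydroxy-3-(4-hydroxy-3-methoxyphenyl)-3-oxopropan-2-yl]-5-methoxybenzyl}dihydrofuran-2(3H)-one | COc1cc(C[C@H]2C(=O)OC[C@@H]2Cc2cc(OC)c(O)c([C@@H](CO)C(=O)c3ccc(O)c(OC)c3)c2)ccc1O | target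

**Step count**

Total: 15 steps. Longest linear sequence: 13 steps (1–4, 6, 7, 9–15, from eugenol 1 to target 27); steps 5 and 8 prepare the ring A bromide and the chiral allylic alcohol.

**Steps most likely to fail**

Step 13. Enolisation of the α-aryl aldehyde by the basic aryl-magnesium reagent may compete with carbonyl addition, eroding the configuration of the benzylic centre or expelling benzyl alcohol by β-elimination. The fallback replaces the basic main-group nucleophile by a non-basic organochromium species in a Nozaki–Hiyama–Kishi coupling. It sets out from aldehyde 22, taken crude from step 12. The aryl iodide 1-(benzyloxy)-4-iodo-2-methoxybenzene F1, made from commercial 4-iodo-2-methoxyphenol with BnBr and K2CO3, is treated with CrCl2 and catalytic NiCl2 in DMF at room temperature. Oxidative addition at nickel and transmetalation give [4-(benzyloxy)-3-methoxyphenyl]chromium dichloride F2, which adds to the aldehyde only, ignoring the lactone and the acidic α-hydrogen. The fallback returns to the route at alcohol 25.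

Step 10. At 180 °C the transfer of chirality may be incomplete through partial ionisation of the secondary allylic ether or a competing boat or axial-methyl pathway. The freshly formed ortho-allyl phenol may also scramble its new benzylic centre through the phenol-assisted enolene (abnormal Claisen) pathway. The fallback gives up the O-to-C sigmatropic shift and makes the aryl–carbon bond intermolecularly by a γ-selective, syn-stereospecific Pd-catalysed allyl–aryl coupling.
- It sets out from phenol 13. Ortho-bromination (NBS, CH2Cl2, 0 °C) should give (3R,4R)-3-[4-(benzyloxy)-3-methoxybenzyl]-4-(3-bromo-4-hydroxy-5-methoxybenzyl)dihydrofuran-2(3H)-one F3.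
- Benzylation (BnBr, K2CO3, DMF) gives (3R,4R)-3-[4-(benzyloxy)-3-methoxybenzyl]-4-[4-(benzyloxy)-3-bromo-5-methoxybenzyl]dihydrofuran-2(3H)-one F4.
- Borylation with B2(OH)4 (Pd(OAc)2, XPhos, KOAc, EtOH, 80 °C) gives (3R,4R)-3-[4-(benzyloxy)-3-methoxybenzyl]-4-[4-(benzyloxy)-3-(dihydroxyboranyl)-5-methoxybenzyl]dihydrofuran-2(3H)-one F5.
- Alcohol 16 is converted with inversion (AcOH, PPh3, DIAD) into (2R,3E)-5-(benzyloxy)pent-3-en-2-yl acetate F6.
- Coupling of F5 with F6 (Pd(OAc)2, 1,10-phenanthroline, AgSbF6, 1,2-dichloroethane, 60 °C) delivers the aryl group to the γ-carbon on the face from which the acetate departs.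

The fallback returns to the route at benzyl ether 20, so that steps 9 to 11 are bypassed.

Step 4. The aryl group is separated from the four-membered ring by a CH2 group and gives the catalyst little to hold, so discrimination between the two enantiotopic CH2 groups may be insufficient and the lactone may form with too low an enantiomeric purity. The fallback is purification through diastereomers instead of a search for a better catalyst. It sets out from lactone 8 of insufficient purity, which is opened with (S)-1-phenylethylamine (2-hydroxypyridine cat., toluene, 100 °C) to (3R)-3-(hydroxymethyl)-4-[3-methoxy-4-(triisopropylsilyloxy)phenyl]-N-[(1S)-1-phenylethyl]butanamide F7. This is freed from its 3S diastereomer by crystallisation or chromatography and re-lactonised with TsOH in toluene at 80 °C. The fallback returns to the route at 8 as a single enantiomer.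

**Further compounds**

F1 | step 13 | 1-(benzyloxy)-4-iodo-2-methoxybenzene | COc1cc(I)ccc1OCc1ccccc1
F2 | step 13 | [4-(benzyloxy)-3-methoxyphenyl]chromium dichloride | COc1cc([Cr](Cl)Cl)ccc1OCc1ccccc1
F3 | step 10 | (3R,4R)-3-[4-(benzyloxy)-3-methoxybenzyl]-4-(3-bromo-4-hydroxy-5-methoxybenzyl)dihydrofuran-2(3H)-one | COc1cc(C[C@H]2C(=O)OC[C@@H]2Cc2cc(Br)c(O)c(OC)c2)ccc1OCc1ccccc1
F4 | step 10 | (3R,4R)-3-[4-(benzyloxy)-3-methoxybenzyl]-4-[4-(benzyloxy)-3-bromo-5-methoxybenzyl]dihydrofuran-2(3H)-one | COc1cc(C[C@H]2C(=O)OC[C@@H]2Cc2cc(Br)c(OCc3ccccc3)c(OC)c2)ccc1OCc1ccccc1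
F5 | step 10 | (3R,4R)-3-[4-(benzyloxy)-3-methoxybenzyl]-4-[4-(benzyloxy)-3-(dihydroxyboranyl)-5-methoxybenzyl]dihydrofuran-2(3H)-one | COc1cc(C[C@H]2C(=O)OC[C@@H]2Cc2cc(B(O)O)c(OCc3ccccc3)c(OC)c2)ccc1OCc1ccccc1
F6 | step 10 | (2R,3E)-5-(benzyloxy)pent-3-en-2-yl acetate | C[C@@H](OC(C)=O)/C=C/COCc1ccccc1
F7 | step 4 | (3R)-3-(hydroxymethyl)-4-[3-methoxy-4-(triisopropylsilyloxy)phenyl]-N-[(1S)-1-phenylethyl]butanamide | C[C@H](NC(=O)C[C@@H](Cc1ccc(O[Si](C(C)C)(C(C)C)C(C)C)c(OC)c1)CO)c1ccccc1
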